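All runs were generated by integration for substances that don't exist; scatter was added.

If the rate of E → Q goes in step with the catalyst X, a flask with half the X should run the same curve, only stretched in time. That was the proposal before the meeting on the south-west flask.

| flask | E | X | time |
|---|---|---|---|
| south-east | 0.0800 M | 0.00800 M |  |
| north-west | 0.160 M | 0.00800 M |  |
| south-west | 0.160 M | 0.00400 M | 3.6 h |

| run | time / h | [Q] / M |
|---|---|---|
| south-east run | 0.13 | 0.0062 |
| south-east run | 0.39 | 0.0166 |
| south-east run | 0.75 | 0.0280 |
| south-east run | 1.2 | 0.0384 |
| south-east run | 1.7 | 0.0492 |
| south-east run | 2.3 | 0.0551 |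
| south-east run | 2.9 | 0.0604 |
| south-east run | 3.6 | 0.0646 |
| north-west run | 0.13 | 0.0125 |
| north-west run | 0.39 | 0.0296 |
| north-west run | 0.75 | 0.0538 |
| north-west run | 1.2 | 0.0737 |
| north-west run | 1.7 | 0.0909 |
| north-west run | 2.3 | 0.1038 |
| north-west run | 2.9 | 0.1142 |
| north-west run | 3.6 | 0.1210 |

(scatter of a reading: 8 × 10⁻⁴ M)

- apparent order in [E] of the starting rate, round the charge of the south-east run (the rate where two percent of its E have turned into Q) (one fixed amount of Q, the same in the runs compared)
- Q in the south-west run at 3.6 h, as a share of the E charged

- Overall: E -> Q, with X as catalyst.
- Constant volume, constant temperature.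
- An order is taken over about fifteen percent of the charge, up and down.

The first speaker took the order in [E] from the earliest readings. At 0.13 h the north-west run, with twice the E of the south-east run, held 0.0125 M of Q against 0.0062 M, which gives an order of 1.01. She warned that a scatter of 8 × 10⁻⁴ M weighs heavily on so small a reading, but she proposed to treat E as first order at fixed [X], the pseudo-first-order picture.

The second speaker then multiplied 3.6 h by the ratio of the two charges of X and obtained 1.80 h, the matching time: the time at which the north-west run, with the same charge of E, has had the same product of [X] and time t as the south-west run has at 3.6 h. Between its readings at 1.7 h and 2.3 h, she read 0.0930 M of Q there, or 58.2% of the E charged.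

A third member objected that both runs hold the same [X], so they cannot test this proportion. The meeting recorded the objection and committed to these two figures.

The forecast gave 0.92 (range 0.75 to 1.05) and 57.5% (range 51% to 65%), with the words “Assuming the rate is proportional to X, which these runs do not test”.

The simulation gives an order of 1.0 and 57.0%.

    X + E → Q + X (63.72 M⁻¹ h⁻¹)
    2 E → Jy (0.6804 M⁻¹ h⁻¹)
    E → Q (0.07272 h⁻¹)

The matching time counts [X] multiplied by t, but E → Q carries no X and keeps to the plain clock. The south-west run gives that step 3.6 h, twice the 1.80 h it has in the north-west run at the matching point. With the passing of E into Q taken out of the south-west run, Q in that run at 3.6 h stands at 48.5% instead of 57.0%. Without that step the apparent order in [X], on which the matching time rests, is 1.0, against 0.88 with it.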